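**Retrosynthetic overview**

1. Target 33 ⇐ O‑demethylation ⇐ Wittig olefination on the C5 arm ⇐ hydroboration/B‑alkyl Suzuki coupling at C7 ⇐ cross‑metathesis at C1 ⇐ bicyclic methyl enol ether 22 (1‑allyl, 7‑methylidene).
2. 22 ⇐ tin‑mediated radical cascade of the monocyclic isopropylidene dione 20 with allyltributylstannane 21, forming C7–C8 and C1–allyl. Ring A (C1, C2, C3, C4, C5, C9) comes from an arene; ring B (C1, C8, C7, C6, C5, C9) is closed last.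
3. Feature used: in ring A the exocyclic C1=C8 isopropylidene sits between the C2 and C9 carbonyls, so C8 is the carbon attacked by a C7 vinyl radical delivered from the 2‑bromoallyl arm on C5; the C1 radical that results then accepts the allyl group.
4. 20 ⇐ selenoxide elimination ⇐ enantioselective alkylative dearomatization at C5 of the fully substituted benzophenone 15 ⇐ three directed ortho‑metalations starting from 5‑methoxyresorcinol.
5. Two spectator groups differ from the target pattern at the key step. C5 carries a saturated 2‑silyloxyethyl arm (made into prenyl by a late Wittig), because a prenyl or allyl group there would capture the C7 radical in a fast 5‑exo closure. C3 carries the benzoyl group from the arene stage, which also blocks C3 during dearomatization.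

Key step: step 11

Remark: locants C1–C9 in the text follow the bicyclo[3.3.1]nonane numbering of the target (C8 = CMe2, C9 = bridging ketone), whereas systematic names of monocyclic compounds use their own numbering; TBDPS = tert‑butyldiphenylsilyl; for the catalyst of step 8, the pseudoenantiomer that favours (6S)‑17 is meant.

**Step 1**
Reactants: 1 5‑methoxyresorcinol
Product: 2 1‑methoxy‑3,5‑bis(methoxymethoxy)benzene
Conditions: MOMCl, i‑Pr2NEt, CH2Cl2, 0 °C to rt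
Reagents that add atoms: chloromethyl methyl ether (MOMCl), COCCl
Why: Base‑mediated O‑alkylation of both phenols should give the bis‑MOM ether, whose acetal oxygens direct the later ortho‑lithiations.

**Step 2**
Reactants: 2 1‑methoxy‑3,5‑bis(methoxymethoxy)benzene; 3 2‑bromopropene
Product: 6 5‑methoxy‑1,3‑bis(methoxymethoxy)‑2‑(prop‑1‑en‑2‑yl)benzene, via aryllithium 4 (not isolated), via arylzinc chloride 5 (not isolated)
Conditions: n‑BuLi, THF, 0 °C; ZnCl2, 0 °C to rt; 3, Pd(PPh3)4 (3 mol %), 50 °C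
Reagents that add atoms: none
Why: Directed ortho‑metalation should occur at the carbon between the two OMOM groups (the future C1), and Negishi coupling of the derived arylzinc with the alkenyl bromide installs the isopropenyl group there.

**Step 3**
Reactants: 6 5‑methoxy‑1,3‑bis(methoxymethoxy)‑2‑(prop‑1‑en‑2‑yl)benzene
Product: 7 5‑methoxy‑1,3‑bis(methoxymethoxy)‑2‑(propan‑2‑yl)benzene
Conditions: H2 (3 atm), Pd/C (10 %), EtOAc, rt
Reagents that add atoms: none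
Why: Heterogeneous catalytic hydrogenation should saturate the 1,1‑disubstituted styrene to the isopropyl group while MOM acetals and aryl ethers are inert.

**Step 4**
Reactants: 7 5‑methoxy‑1,3‑bis(methoxymethoxy)‑2‑(propan‑2‑yl)benzene; 8 ethylene oxide
Product: 10 2‑[6‑methoxy‑2,4‑bis(methoxymethoxy)‑3‑(propan‑2‑yl)phenyl]ethan‑1‑ol, via aryllithium 9 (not isolated)
Conditions: n‑BuLi, TMEDA, THF, 0 °C; 8, −78 °C to rt; H2O
Reagents that add atoms: none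
Why: The two remaining ring positions (each between OMOM and OMe) are equivalent by symmetry, so directed ortho‑metalation followed by epoxide opening should give a single 2‑arylethanol carrying the future C5 arm.

**Step 5**
Reactants: 10 2‑[6‑methoxy‑2,4‑bis(methoxymethoxy)‑3‑(propan‑2‑yl)phenyl]ethan‑1‑ol
Product: 11 tert‑butyl{2‑[6‑methoxy‑2,4‑bis(methoxymethoxy)‑3‑(propan‑2‑yl)phenyl]ethoxy}diphenylsilane
Conditions: TBDPSCl, imidazole, DMF, rt
Reagents that add atoms: tert‑butyl(chloro)diphenylsilane (TBDPSCl), CC(C)(C)[Si](Cl)(c1ccccc1)c1ccccc1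
Why: Silylation of the primary alcohol gives an ether that tolerates organolithium, acid, radical and palladium conditions and has no alkene for the later C7 radical to attack.

**Step 6**
Reactants: 11 tert‑butyl{2‑[6‑methoxy‑2,4‑bis(methoxymethoxy)‑3‑(propan‑2‑yl)phenyl]ethoxy}diphenylsilane; 12 N‑methoxy‑N‑methylbenzamide
Product: 14 [3‑(2‑TBDPSO‑ethyl)‑2‑methoxy‑4,6‑bis(methoxymethoxy)‑5‑(propan‑2‑yl)phenyl](phenyl)methanone, via aryllithium 13 (not isolated)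
Conditions: n‑BuLi, TMEDA, THF, −20 °C; 12, −78 to 0 °C; H2O
Reagents that add atoms: none
Why: Directed ortho‑metalation at the last ring C–H (the future C3, between OMOM and OMe) and acylation with the Weinreb amide, which stops at the ketone through its chelated tetrahedral adduct, should install the benzoyl group.

**Step 7**
Reactants: 14 [3‑(2‑TBDPSO‑ethyl)‑2‑methoxy‑4,6‑bis(methoxymethoxy)‑5‑(propan‑2‑yl)phenyl](phenyl)methanone
Product: 15 [3‑(2‑TBDPSO‑ethyl)‑4,6‑dihydroxy‑2‑methoxy‑5‑(propan‑2‑yl)phenyl](phenyl)methanone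
Conditions: ZnBr2, n‑PrSH, CH2Cl2, 0 °C to rt
Reagents that add atoms: none
Why: Lewis acid–thiol transacetalization cleaves aryl MOM ethers rapidly and should free both phenols without touching the TBDPS ether or the hindered diaryl ketone.

**Step 8**
Reactants: 15 [3‑(2‑TBDPSO‑ethyl)‑4,6‑dihydroxy‑2‑methoxy‑5‑(propan‑2‑yl)phenyl](phenyl)methanone; 16 2,3‑dibromopropene
Product: 17 (6S)‑4‑benzoyl‑6‑(2‑bromoprop‑2‑en‑1‑yl)‑6‑(2‑TBDPSO‑ethyl)‑3‑hydroxy‑5‑methoxy‑2‑(propan‑2‑yl)cyclohexa‑2,4‑dien‑1‑one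
Conditions: 16 (1.2 equiv), O‑allyl‑N‑(9‑anthracenylmethyl)cinchonidinium or ‑cinchoninium bromide (10 mol %, pseudoenantiomer giving 17), CsOH·H2O, toluene–CH2Cl2, −40 °C
Reagents that add atoms: none
Why: Phase‑transfer alkylative dearomatization: the acylphloroglucinol anion, as a chiral ion pair, is C‑alkylated at the allylic bromide at C5, since C3 is deactivated by the benzoyl group and C1 is shielded by isopropyl, and the ammonium cation covers one face of the planar anion to set the C5 stereocentre.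

**Step 9**
Reactants: 17 (6S)‑4‑benzoyl‑6‑(2‑bromoprop‑2‑en‑1‑yl)‑6‑(2‑TBDPSO‑ethyl)‑3‑hydroxy‑5‑methoxy‑2‑(propan‑2‑yl)cyclohexa‑2,4‑dien‑1‑one
Product: 18 (6S)‑4‑benzoyl‑6‑(2‑bromoprop‑2‑en‑1‑yl)‑6‑(2‑TBDPSO‑ethyl)‑5‑methoxy‑2‑(phenylselanyl)‑2‑(propan‑2‑yl)cyclohex‑4‑ene‑1,3‑dione (mixture of epimers at the selenium‑bearing carbon)
Conditions: PhSeCl, pyridine, CH2Cl2, −78 to 0 °C
Reagents that add atoms: phenylselanyl chloride (PhSeCl), Cl[Se]c1ccccc1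
Why: Electrophilic α‑selenenylation of the enolized dione should occur at C1, the only enol carbon that does not carry an acyl group, and the epimer mixture is of no consequence because both epimers eliminate to the same alkene.

**Step 10**
Reactants: 18 (6S)‑4‑benzoyl‑6‑(2‑bromoprop‑2‑en‑1‑yl)‑6‑(2‑TBDPSO‑ethyl)‑5‑methoxy‑2‑(phenylselanyl)‑2‑(propan‑2‑yl)cyclohex‑4‑ene‑1,3‑dione
Product: 20 (6S)‑4‑benzoyl‑6‑(2‑bromoprop‑2‑en‑1‑yl)‑6‑(2‑TBDPSO‑ethyl)‑5‑methoxy‑2‑(propan‑2‑ylidene)cyclohex‑4‑ene‑1,3‑dione, via selenoxide 19 (not isolated)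
Conditions: DMDO (acetone), CH2Cl2, −78 to 0 °C; cold filtration through Florisil, used at once
Reagents that add atoms: none
Why: Selenide oxidation and selenoxide syn‑elimination can only use the isopropyl methine hydrogen, so the C1=C8 isopropylidene forms regiospecifically, and neutral cold conditions are chosen because acid or base would tautomerize it to the isopropenyl enol.

**Step 11**
Reactants: 20 (6S)‑4‑benzoyl‑6‑(2‑bromoprop‑2‑en‑1‑yl)‑6‑(2‑TBDPSO‑ethyl)‑5‑methoxy‑2‑(propan‑2‑ylidene)cyclohex‑4‑ene‑1,3‑dione; 21 allyltributylstannane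
Product: 22 (1S,5R)‑3‑benzoyl‑5‑(2‑TBDPSO‑ethyl)‑4‑methoxy‑8,8‑dimethyl‑7‑methylidene‑1‑(prop‑2‑en‑1‑yl)bicyclo[3.3.1]non‑3‑ene‑2,9‑dione
Conditions: 21 (3 equiv), AIBN (0.2 equiv, in portions), benzene (0.03 M), 80 °C
Reagents that add atoms: none
Why: Proposed new method: Bu3Sn radical (from 21 and AIBN) abstracts bromine from the 2‑bromoallyl arm, the C7 σ‑vinyl radical adds to C8, the β‑carbon of the C1=C8 alkylidene dione, and the C1 radical so formed adds to the terminal carbon of 21 and expels Bu3Sn radical, which carries the chain. The closest known reaction type is a Stork vinyl‑radical cyclization terminated by Keck allyl transfer; new here are a tetrasubstituted alkylidene 1,3‑dione as acceptor and a bridgehead radical as the allyl acceptor. Ring B (C1, C8, C7, C6, C5, C9) closes in the 6‑endo‑trig mode. The new stereocentre C1 is fixed by C5 through the one‑carbon C9 bridge: C8 can only reach C7 on the face of ring A that carries C6, so the allyl group must enter on the other face. The step needs 6‑endo over 5‑exo closure and ring closure ahead of hydrogen transfer or direct allyl transfer to C7; the first is secured by the polarization of the doubly acceptor‑substituted alkene (attack at C1 would leave an unstabilized tertiary radical at C8), the second by the absence of any other alkene within reach of C7 and by a low stannane concentration.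

**Step 12**
Reactants: 22 (1S,5R)‑3‑benzoyl‑5‑(2‑TBDPSO‑ethyl)‑4‑methoxy‑8,8‑dimethyl‑7‑methylidene‑1‑(prop‑2‑en‑1‑yl)bicyclo[3.3.1]non‑3‑ene‑2,9‑dione; 23 2‑methylbut‑2‑ene
Product: 24 (1S,5R)‑3‑benzoyl‑5‑(2‑TBDPSO‑ethyl)‑4‑methoxy‑8,8‑dimethyl‑1‑(3‑methylbut‑2‑en‑1‑yl)‑7‑methylidenebicyclo[3.3.1]non‑3‑ene‑2,9‑dione
Conditions: 23 (excess), second‑generation Grubbs catalyst (H2IMes)(PCy3)Cl2Ru=CHPh (5 mol %), CH2Cl2, 40 °C
Reagents that add atoms: none
Why: Olefin cross‑metathesis should convert the monosubstituted allyl alkene into the prenyl group, while the 1,1‑disubstituted methylidene next to the quaternary C8 is too hindered to react.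

**Step 13**
Reactants: 24 (1S,5R)‑3‑benzoyl‑5‑(2‑TBDPSO‑ethyl)‑4‑methoxy‑8,8‑dimethyl‑1‑(3‑methylbut‑2‑en‑1‑yl)‑7‑methylidenebicyclo[3.3.1]non‑3‑ene‑2,9‑dione; 25 1‑bromo‑2‑methylprop‑1‑ene
Product: 27 (1S,5R,7S)‑3‑benzoyl‑5‑(2‑TBDPSO‑ethyl)‑4‑methoxy‑8,8‑dimethyl‑1,7‑bis(3‑methylbut‑2‑en‑1‑yl)bicyclo[3.3.1]non‑3‑ene‑2,9‑dione, via B‑alkyl‑9‑BBN adduct 26 (not isolated)
Conditions: 9‑BBN, THF, 0 °C to rt; then 25, PdCl2(dppf) (5 mol %), K3PO4 (aq), DMF, rt to 50 °C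
Reagents that add atoms: none
Why: Anti‑Markovnikov hydroboration of the methylidene (much faster than that of the trisubstituted prenyl alkene) should deliver hydrogen to C7 from the exo face, the endo face being covered by the C2–C3–C4 bridge, so the CH2–B arm is endo, and B‑alkyl Suzuki–Miyaura coupling turns it into the endo prenyl group.

**Step 14**
Reactants: 27 (1S,5R,7S)‑3‑benzoyl‑5‑(2‑TBDPSO‑ethyl)‑4‑methoxy‑8,8‑dimethyl‑1,7‑bis(3‑methylbut‑2‑en‑1‑yl)bicyclo[3.3.1]non‑3‑ene‑2,9‑dione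
Product: 28 (1S,5R,7S)‑3‑benzoyl‑5‑(2‑hydroxyethyl)‑4‑methoxy‑8,8‑dimethyl‑1,7‑bis(3‑methylbut‑2‑en‑1‑yl)bicyclo[3.3.1]non‑3‑ene‑2,9‑dione
Conditions: HF·pyridine, pyridine, THF, 0 °C to rt; oxidized without storage
Reagents that add atoms: none
Why: Buffered fluoride desilylation frees the primary alcohol without forming an alkoxide, which could otherwise add to the neighbouring C4 enol ether carbon and displace methanol.

**Step 15**
Reactants: 28 (1S,5R,7S)‑3‑benzoyl‑5‑(2‑hydroxyethyl)‑4‑methoxy‑8,8‑dimethyl‑1,7‑bis(3‑methylbut‑2‑en‑1‑yl)bicyclo[3.3.1]non‑3‑ene‑2,9‑dione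
Product: 29 (1S,5R,7S)‑3‑benzoyl‑4‑methoxy‑8,8‑dimethyl‑1,7‑bis(3‑methylbut‑2‑en‑1‑yl)‑5‑(2‑oxoethyl)bicyclo[3.3.1]non‑3‑ene‑2,9‑dione
Conditions: Dess–Martin periodinane, CH2Cl2, 0 °C to rt
Reagents that add atoms: none
Why: Dess–Martin oxidation should take the primary alcohol to the aldehyde under neutral conditions that leave the alkenes, the enol ether and the ketones unchanged.

**Step 16**
Reactants: 29 (1S,5R,7S)‑3‑benzoyl‑4‑methoxy‑8,8‑dimethyl‑1,7‑bis(3‑methylbut‑2‑en‑1‑yl)‑5‑(2‑oxoethyl)bicyclo[3.3.1]non‑3‑ene‑2,9‑dione; 30 isopropyltriphenylphosphonium iodide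
Product: 32 (1S,5S,7S)‑3‑benzoyl‑4‑methoxy‑8,8‑dimethyl‑1,5,7‑tris(3‑methylbut‑2‑en‑1‑yl)bicyclo[3.3.1]non‑3‑ene‑2,9‑dione, via phosphorus ylide 31 (not isolated)
Conditions: 30, n‑BuLi, THF, 0 °C; then 29, −78 °C to rt
Reagents that add atoms: none
Why: Wittig olefination with the unstabilized isopropylidene ylide should react only at the aldehyde, the ketones being hindered or conjugated, and completes the C5 prenyl group (the descriptor at C5 changes only through the priority rules).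

**Step 17**
Reactants: 32 (1S,5S,7S)‑3‑benzoyl‑4‑methoxy‑8,8‑dimethyl‑1,5,7‑tris(3‑methylbut‑2‑en‑1‑yl)bicyclo[3.3.1]non‑3‑ene‑2,9‑dione
Product: 33 (1S,5R,7S)‑3‑[hydroxy(phenyl)methylidene]‑8,8‑dimethyl‑1,5,7‑tris(3‑methylbut‑2‑en‑1‑yl)bicyclo[3.3.1]nonane‑2,4,9‑trione (CID5471610)
Conditions: LiCl, DMSO, 120 °C; dilute HCl work‑up
Reagents that add atoms: none
Why: Chloride attacks the methyl group of the vinylogous ester (Krapcho‑type O‑demethylation) and the liberated enolized β‑triketone is the target, with no stereocentre at risk.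

**Compound list**

1 | 5‑methoxyresorcinol (5‑methoxybenzene‑1,3‑diol) | COc1cc(O)cc(O)c1 | starting material
2 | 1‑methoxy‑3,5‑bis(methoxymethoxy)benzene | COCOc1cc(OC)cc(OCOC)c1 | intermediate
3 | 2‑bromopropene | CC(Br)=C | starting material
4 | [4‑methoxy‑2,6‑bis(methoxymethoxy)phenyl]lithium | [Li]c1c(OCOC)cc(OC)cc1OCOC | intermediate
5 | [4‑methoxy‑2,6‑bis(methoxymethoxy)phenyl]zinc chloride | Cl[Zn]c1c(OCOC)cc(OC)cc1OCOC | intermediate
6 | 5‑methoxy‑1,3‑bis(methoxymethoxy)‑2‑(prop‑1‑en‑2‑yl)benzene | CC(=C)c1c(OCOC)cc(OC)cc1OCOC | intermediate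
7 | 5‑methoxy‑1,3‑bis(methoxymethoxy)‑2‑(propan‑2‑yl)benzene | CC(C)c1c(OCOC)cc(OC)cc1OCOC | intermediate
8 | ethylene oxide (oxirane) | C1CO1 | starting material
9 | [6‑methoxy‑2,4‑bis(methoxymethoxy)‑3‑(propan‑2‑yl)phenyl]lithium | [Li]c1c(OC)cc(OCOC)c(C(C)C)c1OCOC | intermediate
10 | 2‑[6‑methoxy‑2,4‑bis(methoxymethoxy)‑3‑(propan‑2‑yl)phenyl]ethan‑1‑ol | OCCc1c(OC)cc(OCOC)c(C(C)C)c1OCOC | intermediate
11 | tert‑butyl{2‑[6‑methoxy‑2,4‑bis(methoxymethoxy)‑3‑(propan‑2‑yl)phenyl]ethoxy}diphenylsilane | CC(C)(C)[Si](OCCc1c(OC)cc(OCOC)c(C(C)C)c1OCOC)(c1ccccc1)c1ccccc1 | intermediate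
12 | N‑methoxy‑N‑methylbenzamide | CON(C)C(=O)c1ccccc1 | starting material
13 | [3‑(2‑TBDPSO‑ethyl)‑2‑methoxy‑4,6‑bis(methoxymethoxy)‑5‑(propan‑2‑yl)phenyl]lithium | CC(C)(C)[Si](OCCc1c(OC)c([Li])c(OCOC)c(C(C)C)c1OCOC)(c1ccccc1)c1ccccc1 | intermediate
14 | [3‑(2‑TBDPSO‑ethyl)‑2‑methoxy‑4,6‑bis(methoxymethoxy)‑5‑(propan‑2‑yl)phenyl](phenyl)methanone | CC(C)(C)[Si](OCCc1c(OC)c(C(=O)c2ccccc2)c(OCOC)c(C(C)C)c1OCOC)(c1ccccc1)c1ccccc1 | intermediate
15 | [3‑(2‑TBDPSO‑ethyl)‑4,6‑dihydroxy‑2‑methoxy‑5‑(propan‑2‑yl)phenyl](phenyl)methanone | CC(C)(C)[Si](OCCc1c(OC)c(C(=O)c2ccccc2)c(O)c(C(C)C)c1O)(c1ccccc1)c1ccccc1 | intermediate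
16 | 2,3‑dibromopropene | C=C(Br)CBr | starting material
17 | (6S)‑4‑benzoyl‑6‑(2‑bromoprop‑2‑en‑1‑yl)‑6‑(2‑TBDPSO‑ethyl)‑3‑hydroxy‑5‑methoxy‑2‑(propan‑2‑yl)cyclohexa‑2,4‑dien‑1‑one | CC(C)(C)[Si](OCC[C@@]1(CC(Br)=C)C(=O)C(C(C)C)=C(O)C(C(=O)c2ccccc2)=C1OC)(c1ccccc1)c1ccccc1 | intermediate
18 | (6S)‑4‑benzoyl‑6‑(2‑bromoprop‑2‑en‑1‑yl)‑6‑(2‑TBDPSO‑ethyl)‑5‑methoxy‑2‑(phenylselanyl)‑2‑(propan‑2‑yl)cyclohex‑4‑ene‑1,3‑dione (epimers at C2 of this name) | CC(C)(C)[Si](OCC[C@@]1(CC(Br)=C)C(=O)C([Se]c2ccccc2)(C(C)C)C(=O)C(C(=O)c2ccccc2)=C1OC)(c1ccccc1)c1ccccc1 | intermediate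
19 | selenoxide of 18, (6S)‑4‑benzoyl‑2‑(benzeneseleninyl)‑6‑(2‑bromoprop‑2‑en‑1‑yl)‑6‑(2‑TBDPSO‑ethyl)‑5‑methoxy‑2‑(propan‑2‑yl)cyclohex‑4‑ene‑1,3‑dione | CC(C)(C)[Si](OCC[C@@]1(CC(Br)=C)C(=O)C([Se](=O)c2ccccc2)(C(C)C)C(=O)C(C(=O)c2ccccc2)=C1OC)(c1ccccc1)c1ccccc1 | intermediate
20 | (6S)‑4‑benzoyl‑6‑(2‑bromoprop‑2‑en‑1‑yl)‑6‑(2‑TBDPSO‑ethyl)‑5‑methoxy‑2‑(propan‑2‑ylidene)cyclohex‑4‑ene‑1,3‑dione | CC(C)(C)[Si](OCC[C@@]1(CC(Br)=C)C(=O)C(=C(C)C)C(=O)C(C(=O)c2ccccc2)=C1OC)(c1ccccc1)c1ccccc1 | intermediate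
21 | allyltributylstannane | C=CC[Sn](CCCC)(CCCC)CCCC | starting material
22 | (1S,5R)‑3‑benzoyl‑5‑(2‑TBDPSO‑ethyl)‑4‑methoxy‑8,8‑dimethyl‑7‑methylidene‑1‑(prop‑2‑en‑1‑yl)bicyclo[3.3.1]non‑3‑ene‑2,9‑dione | C=C1C[C@@]2(CCO[Si](c3ccccc3)(c3ccccc3)C(C)(C)C)C(OC)=C(C(=O)c3ccccc3)C(=O)[C@](CC=C)(C2=O)C1(C)C | intermediate
23 | 2‑methylbut‑2‑ene | CC=C(C)C | starting material
24 | (1S,5R)‑3‑benzoyl‑5‑(2‑TBDPSO‑ethyl)‑4‑methoxy‑8,8‑dimethyl‑1‑(3‑methylbut‑2‑en‑1‑yl)‑7‑methylidenebicyclo[3.3.1]non‑3‑ene‑2,9‑dione | C=C1C[C@@]2(CCO[Si](c3ccccc3)(c3ccccc3)C(C)(C)C)C(OC)=C(C(=O)c3ccccc3)C(=O)[C@](CC=C(C)C)(C2=O)C1(C)C | intermediate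
25 | 1‑bromo‑2‑methylprop‑1‑ene | CC(C)=CBr | starting material
26 | (1S,5R,7S)‑3‑benzoyl‑7‑[(9‑borabicyclo[3.3.1]nonan‑9‑yl)methyl]‑5‑(2‑TBDPSO‑ethyl)‑4‑methoxy‑8,8‑dimethyl‑1‑(3‑methylbut‑2‑en‑1‑yl)bicyclo[3.3.1]non‑3‑ene‑2,9‑dione | C1CC2CCCC(C1)B2C[C@H]1C[C@@]2(CCO[Si](c3ccccc3)(c3ccccc3)C(C)(C)C)C(OC)=C(C(=O)c3ccccc3)C(=O)[C@](CC=C(C)C)(C2=O)C1(C)C | intermediate
27 | (1S,5R,7S)‑3‑benzoyl‑5‑(2‑TBDPSO‑ethyl)‑4‑methoxy‑8,8‑dimethyl‑1,7‑bis(3‑methylbut‑2‑en‑1‑yl)bicyclo[3.3.1]non‑3‑ene‑2,9‑dione | CC(C)=CC[C@H]1C[C@@]2(CCO[Si](c3ccccc3)(c3ccccc3)C(C)(C)C)C(OC)=C(C(=O)c3ccccc3)C(=O)[C@](CC=C(C)C)(C2=O)C1(C)C | intermediate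
28 | (1S,5R,7S)‑3‑benzoyl‑5‑(2‑hydroxyethyl)‑4‑methoxy‑8,8‑dimethyl‑1,7‑bis(3‑methylbut‑2‑en‑1‑yl)bicyclo[3.3.1]non‑3‑ene‑2,9‑dione | CC(C)=CC[C@H]1C[C@@]2(CCO)C(OC)=C(C(=O)c3ccccc3)C(=O)[C@](CC=C(C)C)(C2=O)C1(C)C | intermediate
29 | (1S,5R,7S)‑3‑benzoyl‑4‑methoxy‑8,8‑dimethyl‑1,7‑bis(3‑methylbut‑2‑en‑1‑yl)‑5‑(2‑oxoethyl)bicyclo[3.3.1]non‑3‑ene‑2,9‑dione | CC(C)=CC[C@H]1C[C@@]2(CC=O)C(OC)=C(C(=O)c3ccccc3)C(=O)[C@](CC=C(C)C)(C2=O)C1(C)C | intermediate
30 | isopropyltriphenylphosphonium iodide | CC(C)[P+](c1ccccc1)(c1ccccc1)c1ccccc1.[I-] | starting material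
31 | isopropylidenetriphenylphosphorane | CC(C)=P(c1ccccc1)(c1ccccc1)c1ccccc1 | intermediate
32 | (1S,5S,7S)‑3‑benzoyl‑4‑methoxy‑8,8‑dimethyl‑1,5,7‑tris(3‑methylbut‑2‑en‑1‑yl)bicyclo[3.3.1]non‑3‑ene‑2,9‑dione | CC(C)=CC[C@H]1C[C@@]2(CC=C(C)C)C(OC)=C(C(=O)c3ccccc3)C(=O)[C@](CC=C(C)C)(C2=O)C1(C)C | intermediate
33 | (1S,5R,7S)‑3‑[hydroxy(phenyl)methylidene]‑8,8‑dimethyl‑1,5,7‑tris(3‑methylbut‑2‑en‑1‑yl)bicyclo[3.3.1]nonane‑2,4,9‑trione | CC(C)=CC[C@H]1C[C@@]2(CC=C(C)C)C(=O)/C(=C(/O)c3ccccc3)C(=O)[C@](CC=C(C)C)(C2=O)C1(C)C | target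

**Step count and risks**

Total step count: 17. Longest linear sequence: 17 steps (from 1).

Steps most likely to fail:

1. Step 11 (proposed new method). The C7 vinyl radical may be quenched by 1,5‑hydrogen transfer from the C5 arm or by direct allyl transfer before it reaches the fully substituted C8, and the hindered bridgehead C1 radical may fail to propagate the allyl‑transfer chain. Fallback with known chemistry, from 20 back to 22: slow addition of tributyltin hydride (Bu3SnH, syringe pump) with AIBN in benzene at 80 °C, a Stork‑type reductive vinyl‑radical cyclization without any competing allyl donor, should give the C1–H bicycle (1S,5R)‑3‑benzoyl‑5‑(2‑TBDPSO‑ethyl)‑4‑methoxy‑8,8‑dimethyl‑7‑methylidenebicyclo[3.3.1]non‑3‑ene‑2,9‑dione F1. Bridgehead deprotonation of F1 with lithium 2,2,6,6‑tetramethylpiperidide (LiTMP, THF, −78 °C) and alkylation with allyl bromide, the usual way of substituting the bridgeheads of this bicyclic trione class, then returns to 22, so the C1–allyl bond is made by enolate chemistry instead of radical capture.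

2. Step 8. Enantiofacial discrimination by the chiral ion pair may be insufficient, and some alkylation may leak to C1 or to oxygen. Fallback, from 15 back to 17: uncatalysed alkylation with 16 (K2CO3, acetone, rt) should give the racemate, rac‑4‑benzoyl‑6‑(2‑bromoprop‑2‑en‑1‑yl)‑6‑(2‑TBDPSO‑ethyl)‑3‑hydroxy‑5‑methoxy‑2‑(propan‑2‑yl)cyclohexa‑2,4‑dien‑1‑one F2. This acidic vinylogous acid would be resolved by crystallization of its salt with 1‑phenylethylamine (the enantiomer that crystallizes with the (6S)‑acid), the 1‑phenylethylammonium enolate of (6S)‑17 F3, and acidification of the salt returns to 17.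

3. Step 13. The dialkylborane may reduce the C2 or benzoyl carbonyl in competition with its slow addition to the hindered methylidene, and hydride delivery to the endo face would give the wrong C7 epimer, which cannot be corrected later. Fallback, from 24 back to 27: iridium‑catalysed hydroboration with pinacolborane ([Ir(cod)Cl]2, dppm, CH2Cl2, rt), which does not reduce ketones, should give the isolable primary boronate (1S,5R,7S)‑3‑benzoyl‑5‑(2‑TBDPSO‑ethyl)‑4‑methoxy‑8,8‑dimethyl‑1‑(3‑methylbut‑2‑en‑1‑yl)‑7‑[(4,4,5,5‑tetramethyl‑1,3,2‑dioxaborolan‑2‑yl)methyl]bicyclo[3.3.1]non‑3‑ene‑2,9‑dione F4, whose C7 configuration can be checked before it is used. Suzuki–Miyaura coupling of F4 with 25 (Pd(OAc)2, SPhos, K3PO4, toluene–H2O, 80 °C) returns to 27.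

**Further compounds**

F1 | step 11 | (1S,5R)‑3‑benzoyl‑5‑(2‑TBDPSO‑ethyl)‑4‑methoxy‑8,8‑dimethyl‑7‑methylidenebicyclo[3.3.1]non‑3‑ene‑2,9‑dione | C=C1C[C@@]2(CCO[Si](c3ccccc3)(c3ccccc3)C(C)(C)C)C(OC)=C(C(=O)c3ccccc3)C(=O)[C@H](C2=O)C1(C)C
F2 | step 8 | rac‑4‑benzoyl‑6‑(2‑bromoprop‑2‑en‑1‑yl)‑6‑(2‑TBDPSO‑ethyl)‑3‑hydroxy‑5‑methoxy‑2‑(propan‑2‑yl)cyclohexa‑2,4‑dien‑1‑one | CC(C)(C)[Si](OCCC1(CC(Br)=C)C(=O)C(C(C)C)=C(O)C(C(=O)c2ccccc2)=C1OC)(c1ccccc1)c1ccccc1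
F3 | step 8 | 1‑phenylethylammonium enolate of (6S)‑17 (configuration of the amine not encoded in the SMILES) | CC(C)(C)[Si](OCC[C@@]1(CC(Br)=C)C(=O)C(C(C)C)=C([O-])C(C(=O)c2ccccc2)=C1OC)(c1ccccc1)c1ccccc1.CC([NH3+])c1ccccc1
F4 | step 13 | (1S,5R,7S)‑3‑benzoyl‑5‑(2‑TBDPSO‑ethyl)‑4‑methoxy‑8,8‑dimethyl‑1‑(3‑methylbut‑2‑en‑1‑yl)‑7‑[(4,4,5,5‑tetramethyl‑1,3,2‑dioxaborolan‑2‑yl)methyl]bicyclo[3.3.1]non‑3‑ene‑2,9‑dione | CC1(C)OB(C[C@H]2C[C@@]3(CCO[Si](c4ccccc4)(c4ccccc4)C(C)(C)C)C(OC)=C(C(=O)c4ccccc4)C(=O)[C@](CC=C(C)C)(C3=O)C2(C)C)OC1(C)C
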